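**Plan**

- Retrosynthesis: the eight benzyl ethers are cut first, then C3–OH and C4–H of the upper ring C (syn hydroboration of a C3=C4 alkene), then the C2–aryl bond to ring B (aryl addition to a benzopyrylium ion). C3 itself is then excised from ring C, which shrinks the pyran to a furan, and last the biaryl bond between furan C3 (the later C4) and C6 of the catechin unit is cut.
- Enabling feature: in the upper ring C (O1, C2, C3, C4, C4a, C8a) C3 is the only atom that carries neither an aryl group nor the ring oxygen. Ring C without C3 is therefore the furan ring of a 3-arylbenzofuran, whose electron-rich C2=C3 bond takes up one carbon from a dihalocarbene.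
- Forward: (+)-catechin is benzylated, brominated at C8 and iodinated at C6; 6-hydroxybenzofuran-3(2H)-one gives a benzofuran-3-yl boronate; Suzuki–Miyaura coupling joins the two. The furan ring is expanded to the pyran ring (a 2-ethoxy-2H-chromene), both bromines are removed, ring B is added at C2, and hydroboration–oxidation and hydrogenolysis finish the route.
- Stereochemistry: C2 and C3 of the lower unit come from (+)-catechin. C2 of the upper unit comes from a catalyst-controlled boronate addition. C3 and C4 of the upper unit come from syn addition of borane anti to the C2 aryl group.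

Key step: step 9

Assumption: 6-hydroxybenzofuran-3(2H)-one and 3,4-bis(benzyloxy)phenylboronic acid are bought; the enantiomer of the tartaric acid monoamide catalyst of step 12 that gives the (2R)-chromene is fixed in a model run on a simple 4-aryl-2-ethoxy-2H-chromene and is the one meant.

**Route**

Step 1
Reactants: 1 (+)-catechin
Product: 2 5,7,3',4'-tetra-O-benzyl-(+)-catechin
Conditions: BnBr (4.4 equiv), K2CO3, DMF, 0 °C → 25 °C
Reagents that add atoms: benzyl bromide, BrCc1ccccc1
Why: Williamson ether synthesis in which K2CO3 ionises the four phenols but not the secondary alcohol, so only the phenols are benzylated and no stereocenter is touched.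

Step 2
Reactants: 2 5,7,3',4'-tetra-O-benzyl-(+)-catechin
Product: 3 3,5,7,3',4'-penta-O-benzyl-(+)-catechin
Conditions: NaH, BnBr, Bu4NI (cat.), THF–DMF, 0 °C → 25 °C
Reagents that add atoms: benzyl bromide, BrCc1ccccc1
Why: Williamson ether synthesis of the secondary alkoxide, which makes the C3 oxygen inert to the carbene, organolithium and borane steps that follow.

Step 3
Reactants: 3 3,5,7,3',4'-penta-O-benzyl-(+)-catechin
Product: 4 8-bromo-3,5,7,3',4'-penta-O-benzyl-(+)-catechin
Conditions: NBS (1.0 equiv), CH2Cl2, −78 °C → 0 °C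
Reagents that add atoms: N-bromosuccinimide, BrN1C(=O)CCC1=O
Why: Electrophilic aromatic bromination of the trioxygenated ring A, which in per-benzylated flavan-3-ols goes to C8 and leaves C6 as the only free position of that ring.

Step 4
Reactants: 4 8-bromo-3,5,7,3',4'-penta-O-benzyl-(+)-catechin
Product: 5 8-bromo-6-iodo-3,5,7,3',4'-penta-O-benzyl-(+)-catechin
Conditions: NIS (1.05 equiv), CH2Cl2–MeCN, 0 °C → 25 °C, dark
Reagents that add atoms: N-iodosuccinimide, IN1C(=O)CCC1=O
Why: Electrophilic aromatic iodination at C6, the one remaining position of ring A and far more nucleophilic than the dialkoxy ring B, gives a C–I bond that can be coupled in the presence of the C–Br bond.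

Step 5
Reactants: 6 6-hydroxybenzofuran-3(2H)-one
Product: 7 6-(benzyloxy)benzofuran-3(2H)-one
Conditions: BnBr, K2CO3, acetone, 25 °C
Reagents that add atoms: benzyl bromide, BrCc1ccccc1
Why: Williamson ether synthesis at the phenol, the most acidic site, with a mild carbonate base that keeps C-alkylation and aldol self-condensation at the methylene group low.

Step 6
Reactants: 7 6-(benzyloxy)benzofuran-3(2H)-one
Product: 8 6-(benzyloxy)benzofuran-3-yl trifluoromethanesulfonate
Conditions: Tf2O, i-Pr2NEt, CH2Cl2, −78 °C → 0 °C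
Reagents that add atoms: trifluoromethanesulfonic anhydride, O=S(=O)(OS(=O)(=O)C(F)(F)F)C(F)(F)F
Why: O-sulfonylation of the enol form, which is favoured because the enol is an aromatic benzofuran-3-ol, gives the heteroaryl triflate.

Step 7
Reactants: 8 6-(benzyloxy)benzofuran-3-yl trifluoromethanesulfonate
Product: 9 2-[6-(benzyloxy)benzofuran-3-yl]-4,4,5,5-tetramethyl-1,3,2-dioxaborolane
Conditions: B2pin2, PdCl2(dppf) (3 mol %), KOAc, 1,4-dioxane, 80 °C
Reagents that add atoms: bis(pinacolato)diboron, CC1(C)OB(OC1(C)C)B1OC(C)(C)C(C)(C)O1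
Why: Miyaura borylation of a heteroaryl triflate puts boron on the unhindered coupling partner.

Step 8
Reactants: 5 8-bromo-6-iodo-3,5,7,3',4'-penta-O-benzyl-(+)-catechin; 9 2-[6-(benzyloxy)benzofuran-3-yl]-4,4,5,5-tetramethyl-1,3,2-dioxaborolane (1.05 equiv)
Product: 10 6-[6-(benzyloxy)benzofuran-3-yl]-8-bromo-3,5,7,3',4'-penta-O-benzyl-(+)-catechin
Conditions: Pd(OAc)2 (5 mol %), SPhos (10 mol %), K3PO4, toluene–H2O (10:1), 80 °C
Reagents that add atoms: none
Why: Suzuki–Miyaura coupling in which oxidative addition into the C–I bond is much faster than into the hindered, electron-rich C–Br bond, and in which boron sits on the benzofuran so that no 2,6-dialkoxyaryl boron species prone to protodeboronation is needed.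

Step 9
Reactants: 10 6-[6-(benzyloxy)benzofuran-3-yl]-8-bromo-3,5,7,3',4'-penta-O-benzyl-(+)-catechin
Product: 13 6-[7-(benzyloxy)-3-bromo-2-ethoxy-2H-chromen-4-yl]-8-bromo-3,5,7,3',4'-penta-O-benzyl-(+)-catechin (both epimers at the acetal carbon), via dibromocyclopropane adduct 11 (not isolated), via 3-bromobenzopyrylium bromide 12 (not isolated)
Conditions: CHBr3 (3 equiv), NaOEt (6 equiv), hexane–THF, −10 °C → 25 °C; chromatography on Et3N-treated silica
Reagents that add atoms: bromoform, BrC(Br)Br; sodium ethoxide, CC[O-].[Na+]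
Why: Sodium ethoxide deprotonates bromoform and the tribromomethanide loses bromide to give dibromocarbene, which adds in a (2+1) cycloaddition across the enol-ether-like C2=C3 bond of the furan ring, bonding first at the unhindered C2 while charge builds at the aryl-bearing C3; the endo bromide of adduct 11 then ionises with disrotatory electrocyclic opening of the C1a–C6b bond to the aromatic benzopyrylium bromide 12, to which ethoxide adds. The closest known reaction type is the Ciamician–Dennstedt dihalocarbene ring expansion, in the form long used to turn benzofurans into 2-alkoxy-3-halo-2H-chromenes. The six-membered ring is not closed from a chain but grows out of the five-membered furan ring by insertion of the carbene carbon between C2 and C3 (cyclopropanation, then cleavage of the bond common to both rings). The only new stereocenter is the acetal carbon C2, formed without control as a mixture of epimers, which is harmless because this carbon becomes planar again in step 12. The step needs site selectivity of the carbene for the furan double bond over five benzene rings and six benzyl ethers, which the much higher nucleophilicity of the vinyl ether bond should secure, and capture of the cation at C2, which the aryl group blocking C4 and the hard alkoxide should secure.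

Step 10
Reactants: 13 6-[7-(benzyloxy)-3-bromo-2-ethoxy-2H-chromen-4-yl]-8-bromo-3,5,7,3',4'-penta-O-benzyl-(+)-catechin
Product: 15 6-[7-(benzyloxy)-2-ethoxy-2H-chromen-4-yl]-3,5,7,3',4'-penta-O-benzyl-(+)-catechin (both epimers at the acetal carbon), via 3,8'-dilithio intermediate 14 (not isolated)
Conditions: t-BuLi (4.2 equiv), THF, −78 °C, 15 min; then MeOH, −78 °C → 25 °C
Reagents that add atoms: tert-butyllithium (lithium in intermediate 14 only), [Li]C(C)(C)C
Why: Bromine–lithium exchange at the vinylic and the aryl C–Br bond at −78 °C, where exchange outruns deprotonation of benzyl ethers and the β-alkoxy vinyllithium does not yet eliminate, followed by protonation, removes the carbene-derived bromine and the C8 blocking group together.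

Step 11
Reactants: 16 3,4-bis(benzyloxy)phenylboronic acid
Product: 17 diethyl [3,4-bis(benzyloxy)phenyl]boronate
Conditions: EtOH, toluene, azeotropic removal of water, 3 Å molecular sieves; used crude
Reagents that add atoms: ethanol, CCO
Why: Esterification of the boronic acid with ethanol under removal of water gives the dialkyl boronate that can exchange ligands with the chiral dihydroxy acid catalyst.

Step 12
Reactants: 15 6-[7-(benzyloxy)-2-ethoxy-2H-chromen-4-yl]-3,5,7,3',4'-penta-O-benzyl-(+)-catechin; 17 diethyl [3,4-bis(benzyloxy)phenyl]boronate (2 equiv)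
Product: 18 6-{(2R)-7-(benzyloxy)-2-[3,4-bis(benzyloxy)phenyl]-2H-chromen-4-yl}-3,5,7,3',4'-penta-O-benzyl-(+)-catechin
Conditions: tartaric acid mono(N,N-dibenzylamide) (single enantiomer, 10 mol %), Yb(OTf)3 (8 mol %), EtOAc, −20 °C, dark
Reagents that add atoms: none
Why: Petasis-type addition of an aryl boronate to the benzopyrylium ion formed from the chromene acetal, in which the acid pair ionises the acetal and the boronate bound to the chiral dihydroxy acid delivers the electron-rich aryl group to C2 (C4 is blocked by its aryl group) inside the chiral ion pair, so that the catalyst sets the C2 configuration, 2R by the sequence rules at this stage.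

Step 13
Reactants: 18 6-{(2R)-7-(benzyloxy)-2-[3,4-bis(benzyloxy)phenyl]-2H-chromen-4-yl}-3,5,7,3',4'-penta-O-benzyl-(+)-catechin
Product: 20 (2S,3R,4R)-7-(benzyloxy)-2-[3,4-bis(benzyloxy)phenyl]-4-[3,5,7,3',4'-penta-O-benzyl-(+)-catechin-6-yl]chroman-3-ol, via C3 alkylborane 19 (not isolated)
Conditions: BH3·SMe2 (3 equiv), THF, 0 °C → 25 °C; then NaOH (aq), H2O2, 0 °C → 25 °C
Reagents that add atoms: borane–dimethyl sulfide (boron in intermediate 19 only), B.CSC; hydrogen peroxide, OO
Why: Hydroboration–oxidation in which boron adds to the less substituted, non-benzylic C3 and hydrogen to C4 in a syn fashion on the face opposite the C2 aryl group, and oxidation with retention gives the 2,3-trans-3,4-trans alcohol, so that C2 controls C3 and C4.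

Step 14
Reactants: 20 (2S,3R,4R)-7-(benzyloxy)-2-[3,4-bis(benzyloxy)phenyl]-4-[3,5,7,3',4'-penta-O-benzyl-(+)-catechin-6-yl]chroman-3-ol
Product: 21 (2S,3R,4R)-2-(3,4-dihydroxyphenyl)-4-[(2R,3S)-2-(3,4-dihydroxyphenyl)-3,5,7-trihydroxychroman-6-yl]chromane-3,7-diol, the target
Conditions: H2 (1 atm), Pd(OH)2/C, THF–MeOH–H2O, 25 °C; filtration and freeze-drying under argon
Reagents that add atoms: none
Why: Hydrogenolysis of the eight benzyl ethers under neutral conditions should leave the flavan C–O bonds and the acid-stable interflavan bond of the 5-deoxy upper unit intact.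

**Compound list**

1 | (+)-catechin, (2R,3S)-2-(3,4-dihydroxyphenyl)chromane-3,5,7-triol | O[C@H]1Cc2c(O)cc(O)cc2O[C@@H]1c1ccc(O)c(O)c1 | starting material
2 | 5,7,3',4'-tetra-O-benzyl-(+)-catechin | c1c(OCc3ccccc3)cc2c(c1OCc1ccccc1)C[C@H](O)[C@@H](c1ccc(OCc3ccccc3)c(OCc3ccccc3)c1)O2 | intermediate
3 | 3,5,7,3',4'-penta-O-benzyl-(+)-catechin | c1c(OCc3ccccc3)cc2c(c1OCc1ccccc1)C[C@H](OCc1ccccc1)[C@@H](c1ccc(OCc3ccccc3)c(OCc3ccccc3)c1)O2 | intermediate
4 | 8-bromo-3,5,7,3',4'-penta-O-benzyl-(+)-catechin | c1c(OCc3ccccc3)c(Br)c2c(c1OCc1ccccc1)C[C@H](OCc1ccccc1)[C@@H](c1ccc(OCc3ccccc3)c(OCc3ccccc3)c1)O2 | intermediate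
5 | 8-bromo-6-iodo-3,5,7,3',4'-penta-O-benzyl-(+)-catechin | Ic1c(OCc3ccccc3)c(Br)c2c(c1OCc1ccccc1)C[C@H](OCc1ccccc1)[C@@H](c1ccc(OCc3ccccc3)c(OCc3ccccc3)c1)O2 | intermediate
6 | 6-hydroxybenzofuran-3(2H)-one | O=C1COc2cc(O)ccc21 | starting material
7 | 6-(benzyloxy)benzofuran-3(2H)-one | O=C1COc2cc(OCc3ccccc3)ccc21 | intermediate
8 | 6-(benzyloxy)benzofuran-3-yl trifluoromethanesulfonate | FC(F)(F)S(=O)(=O)Oc1coc2cc(OCc3ccccc3)ccc12 | intermediate
9 | 2-[6-(benzyloxy)benzofuran-3-yl]-4,4,5,5-tetramethyl-1,3,2-dioxaborolane | CC1(C)OB(OC1(C)C)c1coc2cc(OCc3ccccc3)ccc12 | intermediate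
10 | 6-[6-(benzyloxy)benzofuran-3-yl]-8-bromo-3,5,7,3',4'-penta-O-benzyl-(+)-catechin | c1oc2cc(OCc3ccccc3)ccc2c1-c1c(OCc3ccccc3)c(Br)c2c(c1OCc1ccccc1)C[C@H](OCc1ccccc1)[C@@H](c1ccc(OCc3ccccc3)c(OCc3ccccc3)c1)O2 | intermediate
11 | 1,1-dibromo-1a,6b-dihydro-1H-cyclopropa[b]benzofuran adduct of 10 (5-benzyloxy, catechin unit at C6b, both cis-fused diastereomers) | BrC1(Br)C2Oc3cc(OCc4ccccc4)ccc3C12c1c(OCc3ccccc3)c(Br)c2c(c1OCc1ccccc1)C[C@H](OCc1ccccc1)[C@@H](c1ccc(OCc3ccccc3)c(OCc3ccccc3)c1)O2 | intermediate (not isolated)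
12 | 7-(benzyloxy)-3-bromo-4-[8-bromo-penta-O-benzyl-(+)-catechin-6-yl]chromenylium bromide | Brc1c[o+]c2cc(OCc3ccccc3)ccc2c1-c1c(OCc3ccccc3)c(Br)c2c(c1OCc1ccccc1)C[C@H](OCc1ccccc1)[C@@H](c1ccc(OCc3ccccc3)c(OCc3ccccc3)c1)O2.[Br-] | intermediate (not isolated)
13 | 6-[7-(benzyloxy)-3-bromo-2-ethoxy-2H-chromen-4-yl]-8-bromo-3,5,7,3',4'-penta-O-benzyl-(+)-catechin (both acetal epimers) | CCOC1Oc2cc(OCc3ccccc3)ccc2C(=C1Br)c1c(OCc3ccccc3)c(Br)c2c(c1OCc1ccccc1)C[C@H](OCc1ccccc1)[C@@H](c1ccc(OCc3ccccc3)c(OCc3ccccc3)c1)O2 | intermediate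
14 | 3,8'-dilithio derivative of 13 (lithium in place of both bromines) | CCOC1Oc2cc(OCc3ccccc3)ccc2C(=C1[Li])c1c(OCc3ccccc3)c([Li])c2c(c1OCc1ccccc1)C[C@H](OCc1ccccc1)[C@@H](c1ccc(OCc3ccccc3)c(OCc3ccccc3)c1)O2 | intermediate (not isolated)
15 | 6-[7-(benzyloxy)-2-ethoxy-2H-chromen-4-yl]-3,5,7,3',4'-penta-O-benzyl-(+)-catechin (both acetal epimers) | CCOC1Oc2cc(OCc3ccccc3)ccc2C(=C1)c1c(OCc3ccccc3)cc2c(c1OCc1ccccc1)C[C@H](OCc1ccccc1)[C@@H](c1ccc(OCc3ccccc3)c(OCc3ccccc3)c1)O2 | intermediate
16 | 3,4-bis(benzyloxy)phenylboronic acid | OB(O)c1ccc(OCc2ccccc2)c(OCc2ccccc2)c1 | starting material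
17 | diethyl [3,4-bis(benzyloxy)phenyl]boronate | CCOB(OCC)c1ccc(OCc2ccccc2)c(OCc2ccccc2)c1 | intermediate
18 | 6-{(2R)-7-(benzyloxy)-2-[3,4-bis(benzyloxy)phenyl]-2H-chromen-4-yl}-3,5,7,3',4'-penta-O-benzyl-(+)-catechin | c1ccccc1COc1ccc2c(c1)O[C@@H](c1ccc(OCc3ccccc3)c(OCc3ccccc3)c1)C=C2c1c(OCc3ccccc3)cc2c(c1OCc1ccccc1)C[C@H](OCc1ccccc1)[C@@H](c1ccc(OCc3ccccc3)c(OCc3ccccc3)c1)O2 | intermediate
19 | C3 alkylborane from 18 (BH2 at C3 trans to the C2 aryl group, new H at C4 cis to boron) | c1ccccc1COc1ccc2c(c1)O[C@@H](c1ccc(OCc3ccccc3)c(OCc3ccccc3)c1)[C@H](B)[C@H]2c1c(OCc3ccccc3)cc2c(c1OCc1ccccc1)C[C@H](OCc1ccccc1)[C@@H](c1ccc(OCc3ccccc3)c(OCc3ccccc3)c1)O2 | intermediate (not isolated)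
20 | (2S,3R,4R)-7-(benzyloxy)-2-[3,4-bis(benzyloxy)phenyl]-4-[3,5,7,3',4'-penta-O-benzyl-(+)-catechin-6-yl]chroman-3-ol | c1ccccc1COc1ccc2c(c1)O[C@@H](c1ccc(OCc3ccccc3)c(OCc3ccccc3)c1)[C@H](O)[C@H]2c1c(OCc3ccccc3)cc2c(c1OCc1ccccc1)C[C@H](OCc1ccccc1)[C@@H](c1ccc(OCc3ccccc3)c(OCc3ccccc3)c1)O2 | intermediate
21 | (2S,3R,4R)-2-(3,4-dihydroxyphenyl)-4-[(2R,3S)-2-(3,4-dihydroxyphenyl)-3,5,7-trihydroxychroman-6-yl]chromane-3,7-diol | Oc1ccc2c(c1)O[C@@H](c1ccc(O)c(O)c1)[C@H](O)[C@H]2c1c(O)cc2c(c1O)C[C@H](O)[C@@H](c1ccc(O)c(O)c1)O2 | target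

**Step count and risks**

Total steps: 14. Longest linear sequence: 10 steps (steps 1–4, 8–10 and 12–14, from (+)-catechin).

Steps most likely to fail:

1. Step 9. The carbene may be used up by ethoxide faster than it adds to the furan double bond, which is shielded on one side by the di-ortho-substituted aryl group, or the adduct may open sluggishly. The fallback gives up the ring expansion, sets out from 5 and comes back at 15. 4'-(Benzyloxy)-2'-hydroxyacetophenone is condensed with diethyl carbonate (NaH, toluene, reflux) to 7-(benzyloxy)-4-hydroxycoumarin F1, which is converted with Tf2O/Et3N into 7-(benzyloxy)-2-oxo-2H-chromen-4-yl triflate F2. Iodide 5 is turned by zinc insertion (Zn, LiCl, THF) into the arylzinc iodide F3, and a Negishi coupling of F2 and F3 (Pd(OAc)2, SPhos) gives 7-(benzyloxy)-4-[8-bromo-penta-O-benzyl-(+)-catechin-6-yl]coumarin F4. DIBAL-H at −78 °C gives the lactol, the 8'-bromo 2H-chromen-2-ol F5. EtOH/PPTS gives its ethyl acetal F6, and t-BuLi followed by MeOH removes the aryl bromine to give 15.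

2. Step 12. The aryl transfer may be slow at the hindered, electron-rich benzopyrylium ion, or the facial selectivity within the ion pair may be poor. The fallback sets out from 15 and comes back at 18. Acetal 15 is hydrolysed (AcOH, THF–H2O) to the lactol 6-[7-(benzyloxy)-2-hydroxy-2H-chromen-4-yl]-penta-O-benzyl-(+)-catechin F7, which is in equilibrium with its ring-opened enal. Aryl(ethyl)zinc F8, made from 16 and Et2Zn, is added to the aldehyde form under control of a chiral amino alcohol ligand (catalytic asymmetric aryl transfer to aldehydes). This gives the (S)-allylic alcohol F9, in which the phenol ring is cis to the carbinol carbon (E by the sequence rules). A Mitsunobu etherification (PPh3, DIAD) then closes the pyran ring by attack of the phenol with inversion to give 18.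

3. Step 13. Borane may add to the face syn to the C2 aryl group, or the C3 borane may undergo β-elimination with opening of the pyran ring.

Further compounds
F1 | step 9 | 7-(benzyloxy)-4-hydroxycoumarin | O=C1C=C(O)c2ccc(OCc3ccccc3)cc2O1
F2 | step 9 | 7-(benzyloxy)-2-oxo-2H-chromen-4-yl trifluoromethanesulfonate | O=C1C=C(OS(=O)(=O)C(F)(F)F)c2ccc(OCc3ccccc3)cc2O1
F3 | step 9 | [8-bromo-3,5,7,3',4'-penta-O-benzyl-(+)-catechin-6-yl]zinc iodide | I[Zn]c1c(OCc3ccccc3)c(Br)c2c(c1OCc1ccccc1)C[C@H](OCc1ccccc1)[C@@H](c1ccc(OCc3ccccc3)c(OCc3ccccc3)c1)O2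
F4 | step 9 | 7-(benzyloxy)-4-[8-bromo-3,5,7,3',4'-penta-O-benzyl-(+)-catechin-6-yl]coumarin | O=C1Oc2cc(OCc3ccccc3)ccc2C(=C1)c1c(OCc3ccccc3)c(Br)c2c(c1OCc1ccccc1)C[C@H](OCc1ccccc1)[C@@H](c1ccc(OCc3ccccc3)c(OCc3ccccc3)c1)O2
F5 | step 9 | 6-[7-(benzyloxy)-2-hydroxy-2H-chromen-4-yl]-8-bromo-3,5,7,3',4'-penta-O-benzyl-(+)-catechin | OC1Oc2cc(OCc3ccccc3)ccc2C(=C1)c1c(OCc3ccccc3)c(Br)c2c(c1OCc1ccccc1)C[C@H](OCc1ccccc1)[C@@H](c1ccc(OCc3ccccc3)c(OCc3ccccc3)c1)O2
F6 | step 9 | 6-[7-(benzyloxy)-2-ethoxy-2H-chromen-4-yl]-8-bromo-3,5,7,3',4'-penta-O-benzyl-(+)-catechin | CCOC1Oc2cc(OCc3ccccc3)ccc2C(=C1)c1c(OCc3ccccc3)c(Br)c2c(c1OCc1ccccc1)C[C@H](OCc1ccccc1)[C@@H](c1ccc(OCc3ccccc3)c(OCc3ccccc3)c1)O2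
F7 | step 12 | 6-[7-(benzyloxy)-2-hydroxy-2H-chromen-4-yl]-3,5,7,3',4'-penta-O-benzyl-(+)-catechin | OC1Oc2cc(OCc3ccccc3)ccc2C(=C1)c1c(OCc3ccccc3)cc2c(c1OCc1ccccc1)C[C@H](OCc1ccccc1)[C@@H](c1ccc(OCc3ccccc3)c(OCc3ccccc3)c1)O2
F8 | step 12 | [3,4-bis(benzyloxy)phenyl](ethyl)zinc | CC[Zn]c1ccc(OCc2ccccc2)c(OCc2ccccc2)c1
F9 | step 12 | (1S,2E)-1-[3,4-bis(benzyloxy)phenyl]-3-[4-(benzyloxy)-2-hydroxyphenyl]-3-[3,5,7,3',4'-penta-O-benzyl-(+)-catechin-6-yl]prop-2-en-1-ol | O[C@H](c1ccc(OCc2ccccc2)c(OCc2ccccc2)c1)/C=C(/c1c(OCc3ccccc3)cc2c(c1OCc1ccccc1)C[C@H](OCc1ccccc1)[C@@H](c1ccc(OCc3ccccc3)c(OCc3ccccc3)c1)O2)c1ccc(OCc2ccccc2)cc1O
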